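All runs were computed on assumed constants.

In a one-step world each monomer charged ends in a chain and each initiator begins one chain, so the length is the reciprocal of the initiator loading, 500 units, whatever the concentration. This flask has other exits, so I correct that figure by the fraction y of the charged free monomer that reaches chains. With x the loading:

n = y / x

| flask | free monomer | transfer agent | protic impurity | initiator | remark | time |
|---|---|---|---|---|---|---|
| Sunday's | 1.2 M | 0.10 M | 0.050 M | 0.2 mol% | run made earlier |  |
| Monday's | 1.3 M | 0.10 M | 0.050 M | 0.2 mol% | run made earlier |  |
| eta | 1.0 M | 0.100 M | 0.0500 M | 0.2 mol% |  | 40 min |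
| epsilon | 1.5 M | 0.100 M | 0.0500 M | 0.2 mol% |  | 40 min |

| run | time / min | monomer in chains / % | free monomer / % |
|---|---|---|---|
| Sunday's | 2.50 | 2.8 | 90.2 |
| Sunday's | 4.00 | 4.3 | 84.2 |
| Sunday's | 8.00 | 7.6 | 76.5 |
| Sunday's | 15.0 | 14.8 | 59.7 |
| Sunday's | 30.0 | 17.1 | 43.6 |
| Monday's | 6.00 | 8.3 | 78.3 |
| Monday's | 12.0 | 13.1 | 66.4 |
| Monday's | 15.0 | 15.0 | 61.7 |
| Monday's | 25.0 | 18.7 | 44.8 |
| Monday's | 30.0 | 20.9 | 42.2 |

(standard deviation of a reading: 1 percentage point)

- which of the two ends with the longer chains by the average number of monomer units in a chain (chains begun, living or dead) ("neither" if they lie within 10%) (eta / epsilon / neither)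
- average number of monomer units in a chain (chains begun, living or dead) at the end, eta
- average number of monomer units in a chain (chains begun, living or dead) at the end, epsilon

- the average divides the monomer in chains by the number of chains begun, living and dead together
- the earlier runs do not show the number of chains; that part of a forecast is a guess

I count no chains from the transfer agent. The runs do not show the number of chains, so this is my guess, and any chain begun by transfer shortens what follows.

One extreme keeps y fixed at the mean of the last readings, 19.0%. Both new flasks then give 95.0, and the answer is "neither".

The other extreme treats chains as the minor branch. At 30.0 min in Sunday's run, 17.1% stands in chains and 39.3% has gone elsewhere. Suppose growth is pseudo-first-order in living ends, whose concentration follows the charge c at fixed loading, while the loss does not follow c. Then y is proportional to c, and I carry the length per molar of charge, Λ: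

Λ = y / (x·c): Sunday's 71.3 M⁻¹, Monday's 80.4 M⁻¹, mean 75.8 M⁻¹

I expect each new flask close to the second extreme, since in Sunday's run chains are the smaller branch. So I commit to n = Λ·c:

eta 75.8, epsilon 114

That puts epsilon ahead by more than the margin.

The forecast expects 60 for eta and 75 for epsilon, so epsilon, and it differs from my count in holding that “Transfer adds chains, but the runs do not show how many”.

The flask gives 79.5 for eta and 117 for epsilon, so epsilon ends longer.

    free monomer + living end → monomer in chains + living end, rate k1*[living end]*[free monomer] (k = 0.130 M⁻¹ s⁻¹)
    free monomer + initiator → living end + monomer in chains (k = 0.00870 M⁻¹ s⁻¹)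
    protic impurity + free monomer → quenched substrate (k = 0.0140 M⁻¹ s⁻¹)
    living end + transfer agent → dead chain (kL = 0.0100 M⁻¹ s⁻¹)
    free monomer → uncatalysed product (k = 3.00 × 10⁻⁴ s⁻¹)

Epsilon's lead comes from its concentration of free monomer: taken to eta's concentration, epsilon gives 79.5 in place of 117. Λ follows that step, since 75.8 and 114 stand beside 79.5 and 117. In a flask like eta but with 0.60 M of free monomer, Λ gives 45.5, and that flask stands at 46.7.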